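Retrosynthetic cuts, in order: the ether bond O–C1' (retro-oxa-Michael, opens tetrahydrofuran ring D); C13–C3' (retro-aldol, releases ring E as an enantiopure cyclohexenone); the C8 methyl (back through a C8/C14 cyclopropyl ketone to an 8(14)-en-13-one); ring C back to an anisole; the C6 oxygen back to benzylic C7; C9–C10 and C4–C5 in one operation; finally C6–C7.
Enabling feature: ring C (C8, C9, C11–C14) has its only heteroatom on C13, para to C9 and meta to C8, and C8 carries C7, the neighbour of oxygenated C6. A 3-methoxyphenyl ring can therefore stand in for ring C, end a cation cascade at C9, hold C13 at the ketone oxidation level and make C7 benzylic.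
Forward order: C6–C7 chain coupling; rings A and B closed together onto aromatic ring C; oxygen moved from C7 to C6; ring C dearomatised; C8 methyl installed; ring E joined at C13; ring D closed last.
Stereochemistry: C5 and C10 come from the chiral acid and the E-alkene chair fold. C6, C9, C8 and C13 are relayed from them (blocked-face hydride delivery, equilibrating protonation, hydroxyl-directed cyclopropanation, equatorial attack on the ketone). C3' is controlled by a C5' silyloxy centre made by CBS reduction and erased later, C2' by hydride attack next to C3', C1' by the bridge geometry, and C6' by equilibration.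
Key step: step 2

Numbering: decalin C1–C10 (gem-dimethyl C4, acetate C6, methyls on C8 and C10). Ring C = C8, C9, C11–C14 (spiro C13). Ring E = C1' (ether CH), C2' (CHOH), C3' (CH bonded to C13), C4' (CH2), C5' (C=O), C6' (CHCH3). Ring D = C13, O, C1', C2', C3'. In "ent-" names the α/β descriptors are those of the mirror-image normal podocarpane, so ent-β always means the face that carries the C10 methyl.
Assumption: the (S)-binaphthol ligand is taken to give the (5R,10R) series, by mirror-image analogy with the (R)-ligand, which gives (5S,10S)-podocarpatrienes; if the sense proves opposite, the antipodal ligand is used.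
Reagent note: the ligand of step 2 is made from commercial (S)-BINOL by mono-O-alkylation with 2-fluorobenzyl bromide and is recovered after the reaction. Dimethyldioxirane is prepared from acetone and Oxone.

Step 1
Reactants: 1 3-methoxybenzyl chloride; 2 geranyl chloride
Product: 4 (E)-1-(4,8-dimethylnona-3,7-dienyl)-3-methoxybenzene, via 3-methoxybenzylmagnesium chloride 3 (not isolated)
Conditions: 1, Mg, THF, 0 °C; then 2, Li2CuCl4 (3 mol %), THF, −10 °C → rt
Reagents that add atoms: magnesium, [Mg] (present in 3 only, not in 4)
Why: Copper-catalysed cross-coupling of a benzylic Grignard reagent with a primary allylic chloride takes place at the CH2Cl carbon without allylic transposition, so the C6–C7 bond forms, the E alkene is kept and no stereocentre arises.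

Step 2
Reactants: 4 (E)-1-(4,8-dimethylnona-3,7-dienyl)-3-methoxybenzene
Product: 5 ent-13-methoxypodocarpa-8,11,13-triene (5R,10R)
Conditions: (S)-2'-(2-fluorobenzyloxy)-1,1'-binaphthalen-2-ol (1.1 equiv), SnCl4 (1.0 equiv), toluene, −78 °C, 2–3 d
Reagents that add atoms: none
Why: SnCl4 binds the naphthol oxygen of the ligand and makes its O–H strongly acidic; this chiral acid protonates C3 of the terminal alkene, C5 of the C5=C10 alkene attacks the developing C4 cation, the arene carbon C9 attacks the developing C10 cation, and loss of the arene proton returns the acid. The closest known reaction is the enantioselective proton-initiated polyene cyclisation of homogeranyl arenes by Lewis-acid-assisted chiral Brønsted acids, a cation–olefin cascade ended by a Friedel–Crafts alkylation. Ring A closes 6-endo-trig at the C5=C10 alkene through a chair (bond C4–C5), and ring B closes as a six-membered Friedel–Crafts ring, endo with respect to the aromatic C8–C9 bond, in a second chair-like fold (bond C9–C10). The absolute configuration at C5 and C10 is fixed by the ligand enantiomer, which selects the protonated alkene face and thereby one of the two mirror-image chair–chair folds, and the trans relation of H5 and the C10 methyl follows from anti addition across the E alkene. The step needs initiation at the terminal alkene, complete second closure instead of proton loss, and para rather than ortho attack; the terminal trisubstituted alkene is the most accessible basic site, the methoxy group makes C9 (para to it) nucleophilic enough to intercept C10, and the other ortho carbon, wedged between side chain and methoxy group, is crowded.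

Step 3
Reactants: 5 ent-13-methoxypodocarpa-8,11,13-triene
Product: 6 ent-13-methoxypodocarpa-8,11,13-trien-7-one
Conditions: CrO3, AcOH–H2O, rt
Reagents that add atoms: chromium trioxide, O=[Cr](=O)=O
Why: Benzylic C–H oxidation by hexavalent chromium is confined to C7, the only benzylic carbon that bears hydrogen (C10 is quaternary), as is usual for O-methylated podocarpatrienes.

Step 4
Reactants: 6 ent-13-methoxypodocarpa-8,11,13-trien-7-one
Product: 7 ent-13-methoxypodocarpa-8,11,13-trien-7-ol (C7 epimers)
Conditions: NaBH4, MeOH–THF, 0 °C
Reagents that add atoms: none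
Why: Borohydride reduction of an aryl ketone; the new C7 carbinol centre is removed in the next step, so its configuration is of no consequence.

Step 5
Reactants: 7 ent-13-methoxypodocarpa-8,11,13-trien-7-ol
Product: 8 ent-13-methoxypodocarpa-6,8,11,13-tetraene
Conditions: TsOH·H2O (5 mol %), toluene, reflux, Dean–Stark
Reagents that add atoms: none
Why: Acid-catalysed E1 dehydration of the benzylic alcohol can lose a proton only from C6 and gives the conjugated C6=C7 styrene, leaving C5 untouched.

Step 6
Reactants: 8 ent-13-methoxypodocarpa-6,8,11,13-tetraene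
Product: 10 ent-13-methoxypodocarpa-8,11,13-trien-6-one, via ent-6α,7α-epoxy-13-methoxypodocarpa-8,11,13-triene 9 (not isolated)
Conditions: dimethyldioxirane, acetone, 0 °C; evaporate; BF3·OEt2 (0.3 equiv), CH2Cl2, −40 °C
Reagents that add atoms: dimethyldioxirane, CC1(C)OO1
Why: Epoxidation from the face opposite the axial C4 and C10 methyls is followed by a Lewis-acid Meinwald rearrangement in which the C7–O bond ionises to the benzylic cation and the aligned axial C6 hydrogen shifts to C7, as in the dihydronaphthalene oxide to 2-tetralone conversion; short contact at low temperature should keep the trans C5 centre from enolising.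

Step 7
Reactants: 10 ent-13-methoxypodocarpa-8,11,13-trien-6-one
Product: 11 ent-13-methoxypodocarpa-8,11,13-trien-6β-ol (5R,6S,10R)
Conditions: LiAlH4, Et2O, 0 °C
Reagents that add atoms: none
Why: Hydride reduction under steric approach control: the face of C6 that carries the axial C4 and C10 methyls is closed, so hydride adds from the H5 face and the hydroxyl ends axial on the methyl face.

Step 8
Reactants: 11 ent-13-methoxypodocarpa-8,11,13-trien-6β-ol
Product: 13 ent-6β-hydroxypodocarp-8-en-13-one, via ent-13-methoxypodocarpa-8,12-dien-6β-ol 12 (not isolated)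
Conditions: Li, NH3(l), THF–t-BuOH, −33 °C; NH4Cl, evaporate NH3; then (CO2H)2 (cat.), THF–MeOH–H2O, rt
Reagents that add atoms: water, O
Why: Birch reduction keeps the methoxy-bearing carbon and both alkyl-bearing carbons sp2 (C12=C13 enol ether, C8=C9 alkene) while the homobenzylic C6 alkoxide is inert, and oxalic acid hydrolyses only the enol ether, which unmasks the C13 ketone without disturbing C6.

Step 9
Reactants: 13 ent-6β-hydroxypodocarp-8-en-13-one
Product: 14 ent-6β-hydroxypodocarp-8(14)-en-13-one (H9 on the face opposite the C10 methyl)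
Conditions: NaOMe (0.2 equiv), MeOH, 0 °C → rt
Reagents that add atoms: none
Why: Base-catalysed β,γ to α,β enone isomerisation through the extended dienolate, with reversible protonation at C9 giving the more stable trans-anti arrangement; base is preferred to acid because the C6 hydroxyl, a vinylogous β-substituent of the enone, is a poor leaving group under these conditions.

Step 10
Reactants: 14 ent-6β-hydroxypodocarp-8(14)-en-13-one
Product: 15 ent-podocarp-8(14)-ene-6β,13β-diol
Conditions: Li[HB(s-Bu)3] (L-Selectride, 2.5 equiv), THF, −78 °C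
Reagents that add atoms: none
Why: 1,2-Reduction of a β,β-disubstituted cyclohexenone by a bulky trialkylborohydride, which arrives along the equatorial trajectory and gives the pseudo-axial allylic alcohol on the face of the C10 methyl, as known for 19-nor-4-en-3-one steroids.

Step 11
Reactants: 15 ent-podocarp-8(14)-ene-6β,13β-diol
Product: 16 ent-8β,14β-methanopodocarpane-6β,13β-diol (cyclopropane C8–CH2–C14)
Conditions: Et2Zn, CH2I2, CH2Cl2, 0 °C → rt
Reagents that add atoms: diiodomethane, ICI
Why: Hydroxyl-directed Simmons–Smith cyclopropanation (Furukawa reagent): the zinc alkoxides of the pseudo-axial allylic C13 hydroxyl and the axial homoallylic C6 hydroxyl both lie on the face of the C10 methyl and deliver CH2 to that otherwise more hindered face of C8=C14, which sets C8 and the temporary centre C14.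

Step 12
Reactants: 16 ent-8β,14β-methanopodocarpane-6β,13β-diol
Product: 17 ent-6β-hydroxy-8β,14β-methanopodocarpan-13-one
Conditions: 2,2,6,6-tetramethylpiperidine-1-oxyl (TEMPO, 0.1 equiv), PhI(OAc)2 (1.1 equiv), CH2Cl2, rt
Reagents that add atoms: none
Why: Nitroxyl-catalysed alcohol oxidation: the crowded oxoammonium ion cannot engage the C6 hydroxyl, which is 1,3-diaxial to the C4 and C10 methyls and the cyclopropane CH2, so only the cyclopropyl carbinol at C13 should be oxidised.

Step 13
Reactants: 17 ent-6β-hydroxy-8β,14β-methanopodocarpan-13-one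
Product: 18 ent-6β-hydroxy-8β-methylpodocarpan-13-one
Conditions: Li, NH3(l)–THF, −78 °C; solid NH4Cl
Reagents that add atoms: none
Why: Dissolving-metal reductive opening of a conjugated cyclopropyl ketone cleaves the exocyclic C14–CH2 bond, the one that overlaps with the carbonyl π system, so the CH2 stays on C8 as a methyl group with C8 unchanged, and the lithium enolate shields C13 from further reduction until the quench.

Step 14
Reactants: 18 ent-6β-hydroxy-8β-methylpodocarpan-13-one
Product: 19 ent-6β-acetoxy-8β-methylpodocarpan-13-one
Conditions: Ac2O, 4-(dimethylamino)pyridine, Et3N, ClCH2CH2Cl, 50 °C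
Reagents that add atoms: acetic anhydride, CC(=O)OC(C)=O
Why: Nucleophile-catalysed acetylation, which handles even tertiary alcohols, should acylate the C6 hydroxyl on warming despite its three 1,3-diaxial methyl neighbours and leaves the ketone alone.

Step 15
Reactants: 20 2-methylcyclohex-2-en-1-one
Product: 21 (R)-2-methylcyclohex-2-en-1-ol
Conditions: (S)-1-methyl-3,3-diphenyltetrahydro-1H,3H-pyrrolo[1,2-c][1,3,2]oxazaborole ((S)-Me-CBS, 10 mol %), BH3·SMe2, THF, −20 °C; MeOH
Reagents that add atoms: none
Why: Corey–Bakshi–Shibata reduction in which the 2-methylvinyl arm acts as the large group and the ring CH2 as the small one, so the (S)-catalyst should deliver hydride to give the R carbinol (future C5').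

Step 16
Reactants: 21 (R)-2-methylcyclohex-2-en-1-ol
Product: 22 (R)-tert-butyldimethyl[(2-methylcyclohex-2-en-1-yl)oxy]silane
Conditions: t-BuMe2SiCl, imidazole, DMF, rt
Reagents that add atoms: tert-butyldimethylsilyl chloride, CC(C)(C)[Si](C)(C)Cl
Why: Imidazole-promoted O-silylation of a secondary allylic alcohol, with no change at the stereocentre.

Step 17
Reactants: 22 (R)-tert-butyldimethyl[(2-methylcyclohex-2-en-1-yl)oxy]silane
Product: 23 (R)-4-(tert-butyldimethylsilyloxy)-3-methylcyclohex-2-en-1-one
Conditions: Rh2(cap)4 (dirhodium tetrakis(caprolactamate), 1 mol %), t-BuOOH, K2CO3, CH2Cl2, rt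
Reagents that add atoms: tert-butyl hydroperoxide, CC(C)(C)OO
Why: Catalytic allylic C–H oxidation through tert-butylperoxyl radicals attacks the ring CH2 next to the =CH terminus (future C2'), the most accessible allylic site, rather than the shielded C–H under the bulky silyl ether or the vinylic methyl, and gives the enone with the carbinol centre intact.

Step 18
Reactants: 23 (R)-4-(tert-butyldimethylsilyloxy)-3-methylcyclohex-2-en-1-one; 19 ent-6β-acetoxy-8β-methylpodocarpan-13-one
Product: 26 C13–C3' aldol adduct (C13 OH axial; C3' equatorial on ring C; C3' S; C5' R), via lithium cross-conjugated dienolate 24 (not isolated), via dichlorocerium dienolate 25 (not isolated)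
Conditions: 23, LiN(i-Pr)2, THF, −78 °C; CeCl3 (anhydrous), −78 °C; 19, −78 °C; AcOH, −78 °C
Reagents that add atoms: lithium diisopropylamide, CC(C)N([Li])C(C)C (lithium in 24 only); cerium trichloride, Cl[Ce](Cl)Cl (in 25 only)
Why: Aldol addition of a preformed, weakly basic cerium enolate to a ketone: kinetic α'-deprotonation gives the cross-conjugated dienolate, which attacks the C13 carbonyl equatorially because the axial path is blocked by the 1,3-diaxial C8 methyl, and bonds through the ring E face opposite the C5' silyloxy group (C3' trans to C5', also the more stable epimer), while the hindered C6 acetate is neither deprotonated nor acylating at −78 °C.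

Step 19
Reactants: 26 C13–C3' aldol adduct
Product: 27 allylic alcohol (C2' OH cis to the C3'–C13 bond; 2'S,3'R,5'R)
Conditions: Li[HB(s-Bu)3] (L-Selectride, 2.5 equiv), THF, −78 °C
Reagents that add atoms: none
Why: 1,2-Reduction of a β,β-disubstituted enone by a bulky trialkylborohydride which, as with 2-alkylcyclohexanones, approaches equatorially next to the large equatorial C3' substituent and gives the axial C2' alcohol cis to it; the low temperature also disfavours retro-aldol cleavage and spares ester and silyl ether.

Step 20
Reactants: 27 allylic alcohol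
Product: 28 C2' acetate of 27
Conditions: Ac2O (1.5 equiv), pyridine, 4-(dimethylamino)pyridine (5 mol %), CH2Cl2, 0 °C → rt
Reagents that add atoms: acetic anhydride, CC(=O)OC(C)=O
Why: Chemoselective acetylation of the only secondary hydroxyl, the axial tertiary C13 hydroxyl beside ring E being far slower under these mild conditions.

Step 21
Reactants: 28 C2' acetate
Product: 29 C5' alcohol (silyl group removed)
Conditions: HF·pyridine, THF–pyridine, 0 °C → rt
Reagents that add atoms: none
Why: Fluoride-mediated desilylation under non-basic conditions frees the C5' hydroxyl without acetyl migration or ester cleavage.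

Step 22
Reactants: 29 C5' alcohol
Product: 30 enone acetate (C5' ketone conjugated to C6'(CH3)=C1'H; C2' OAc)
Conditions: Dess–Martin periodinane, CH2Cl2, rt
Reagents that add atoms: none
Why: Dess–Martin oxidation of the only oxidisable (secondary allylic) alcohol transposes the enone of ring E to its final position and erases the auxiliary C5' centre, the tertiary C13 hydroxyl being inert.

Step 23
Reactants: 30 enone acetate
Product: 32 target spiro ether CNP0188572.2, via γ-hydroxy enone 31 (not isolated)
Conditions: K2CO3 (0.3 equiv), MeOH, 0 °C → rt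
Reagents that add atoms: none
Why: Mild methanolysis removes the exposed allylic C2' acetate but not the C6 acetate buried under three 1,3-diaxial methyls, and the C13 hydroxyl then closes ring D by a 5-exo-trig intramolecular oxa-Michael addition to C1', possible only on the ring E face that carries C13 (sets C1'), after which the α-centre C6' equilibrates to the equatorial methyl.

Compound list
1 | 3-methoxybenzyl chloride | COc1cccc(CCl)c1 | starting material
2 | geranyl chloride, (E)-1-chloro-3,7-dimethylocta-2,6-diene | CC(C)=CCC/C(C)=C/CCl | starting material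
3 | 3-methoxybenzylmagnesium chloride | COc1cccc(C[Mg]Cl)c1 | intermediate
4 | (E)-1-(4,8-dimethylnona-3,7-dienyl)-3-methoxybenzene | COc1cccc(CC/C=C(\C)CCC=C(C)C)c1 | intermediate
5 | ent-13-methoxypodocarpa-8,11,13-triene, (5R,10R), H5 and C10 methyl trans | COc1ccc2c(c1)CC[C@@H]1C(C)(C)CCC[C@]12C | intermediate
6 | ent-13-methoxypodocarpa-8,11,13-trien-7-one | COc1ccc2c(c1)C(=O)C[C@@H]1C(C)(C)CCC[C@]12C | intermediate
7 | ent-13-methoxypodocarpa-8,11,13-trien-7-ol (C7 epimers) | COc1ccc2c(c1)C(O)C[C@@H]1C(C)(C)CCC[C@]12C | intermediate
8 | ent-13-methoxypodocarpa-6,8,11,13-tetraene | COc1ccc2c(c1)C=C[C@@H]1C(C)(C)CCC[C@]12C | intermediate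
9 | ent-6α,7α-epoxy-13-methoxypodocarpa-8,11,13-triene (epoxide on the H5 face) | COc1ccc2c(c1)[C@H]3O[C@H]3[C@@H]1C(C)(C)CCC[C@]12C | intermediate
10 | ent-13-methoxypodocarpa-8,11,13-trien-6-one | COc1ccc2c(c1)CC(=O)[C@@H]1C(C)(C)CCC[C@]12C | intermediate
11 | ent-13-methoxypodocarpa-8,11,13-trien-6β-ol, axial OH on the C10-methyl face | COc1ccc2c(c1)C[C@H](O)[C@@H]1C(C)(C)CCC[C@]12C | intermediate
12 | ent-13-methoxypodocarpa-8,12-dien-6β-ol (Birch dienol ether) | COC1=CCC2=C(C1)C[C@H](O)[C@@H]1C(C)(C)CCC[C@]12C | intermediate
13 | ent-6β-hydroxypodocarp-8-en-13-one (β,γ-enone) | O=C1CCC2=C(C1)C[C@H](O)[C@@H]1C(C)(C)CCC[C@]12C | intermediate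
14 | ent-6β-hydroxypodocarp-8(14)-en-13-one, H9 opposite the C10 methyl | O[C@H]1CC2=CC(=O)CC[C@H]2[C@]2(C)CCCC(C)(C)[C@@H]12 | intermediate
15 | ent-podocarp-8(14)-ene-6β,13β-diol, both OH on the C10-methyl face | O[C@H]1CC2=C[C@@H](O)CC[C@H]2[C@]2(C)CCCC(C)(C)[C@@H]12 | intermediate
16 | ent-8β,14β-methanopodocarpane-6β,13β-diol, cyclopropane CH2 on the C10-methyl face | O[C@H]1C[C@@]23C[C@H]3[C@@H](O)CC[C@H]2[C@]2(C)CCCC(C)(C)[C@@H]12 | intermediate
17 | ent-6β-hydroxy-8β,14β-methanopodocarpan-13-one | O[C@H]1C[C@@]23C[C@H]3C(=O)CC[C@H]2[C@]2(C)CCCC(C)(C)[C@@H]12 | intermediate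
18 | ent-6β-hydroxy-8β-methylpodocarpan-13-one | O[C@H]1C[C@]2(C)CC(=O)CC[C@H]2[C@]2(C)CCCC(C)(C)[C@@H]12 | intermediate
19 | ent-6β-acetoxy-8β-methylpodocarpan-13-one | CC(=O)O[C@H]1C[C@]2(C)CC(=O)CC[C@H]2[C@]2(C)CCCC(C)(C)[C@@H]12 | intermediate
20 | 2-methylcyclohex-2-en-1-one | CC1=CCCCC1=O | starting material
21 | (R)-2-methylcyclohex-2-en-1-ol | O[C@@H]1CCCC=C1C | intermediate
22 | (R)-tert-butyldimethyl[(2-methylcyclohex-2-en-1-yl)oxy]silane | CC(C)(C)[Si](C)(C)O[C@@H]1CCCC=C1C | intermediate
23 | (R)-4-(tert-butyldimethylsilyloxy)-3-methylcyclohex-2-en-1-one | O=C1C=C(C)[C@H](O[Si](C)(C)C(C)(C)C)CC1 | intermediate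
24 | lithium cross-conjugated dienolate of the ring E enone | [Li]OC1=CC[C@@H](O[Si](C)(C)C(C)(C)C)C(C)=C1 | intermediate
25 | dichlorocerium dienolate of the ring E enone | Cl[Ce](Cl)OC1=CC[C@@H](O[Si](C)(C)C(C)(C)C)C(C)=C1 | intermediate
26 | aldol adduct: keto acetate skeleton with axial 13-OH (C8-methyl face) and, equatorial on C13, C3' of a 5'-silyloxy-6'-methyl-2'-oxocyclohexene ring; C3' S, C5' R, trans | CC(=O)O[C@H]1C[C@]2(C)C[C@@](O)(CC[C@H]2[C@]2(C)CCCC(C)(C)[C@@H]12)[C@@H]1C[C@@H](O[Si](C)(C)C(C)(C)C)C(C)=CC1=O | intermediate
27 | allylic alcohol: C2'=O of the adduct reduced, C2' OH cis to the C3'–C13 bond (2'S,3'R,5'R) | CC(=O)O[C@H]1C[C@]2(C)C[C@@](O)(CC[C@H]2[C@]2(C)CCCC(C)(C)[C@@H]12)[C@@H]1C[C@@H](O[Si](C)(C)C(C)(C)C)C(C)=C[C@@H]1O | intermediate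
28 | C2' acetate of the allylic alcohol | CC(=O)O[C@H]1C[C@]2(C)C[C@@](O)(CC[C@H]2[C@]2(C)CCCC(C)(C)[C@@H]12)[C@@H]1C[C@@H](O[Si](C)(C)C(C)(C)C)C(C)=C[C@@H]1OC(C)=O | intermediate
29 | C5' alcohol (silyl group removed, C2' OAc kept) | CC(=O)O[C@H]1C[C@]2(C)C[C@@](O)(CC[C@H]2[C@]2(C)CCCC(C)(C)[C@@H]12)[C@@H]1C[C@@H](O)C(C)=C[C@@H]1OC(C)=O | intermediate
30 | enone acetate: C5' ketone, C6'(CH3)=C1'H, C2' OAc, free 13-OH | CC(=O)O[C@H]1C[C@]2(C)C[C@@](O)(CC[C@H]2[C@]2(C)CCCC(C)(C)[C@@H]12)[C@@H]1CC(=O)C(C)=C[C@@H]1OC(C)=O | intermediate
31 | γ-hydroxy enone (C2' OH and 13-OH free) | CC(=O)O[C@H]1C[C@]2(C)C[C@@](O)(CC[C@H]2[C@]2(C)CCCC(C)(C)[C@@H]12)[C@@H]1CC(=O)C(C)=C[C@@H]1O | intermediate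
32 | CNP0188572.2: spiro ether with 6-OAc, C8 methyl, C10 methyl and the C13–O bond on one face, H5 and H9 on the other; on ring E the C1'–O, C2'–OH, C3'–C13 and C6'–CH3 bonds are all cis | CC(=O)O[C@H]1C[C@]2(C)C[C@]3(CC[C@H]2[C@]2(C)CCCC(C)(C)[C@@H]12)O[C@@H]1[C@H](O)[C@H]3CC(=O)[C@@H]1C | target

Total step count: 23 (20 on the main line, 3 for the ring E fragment).
Longest linear sequence: 20 steps (steps 1–14, then 18–23).

Steps most likely to fail

Step 18 (aldol union). Proton transfer between the enolate and the enolisable ketone, reversal of the addition before the quench, and erosion of the C3' face selectivity through enolisation of the adduct may all cut into the coupling. The fallback replaces acid–base enolate chemistry by a reductive Reformatsky-type coupling and sets out from 23 and 19. Compound 23 is silylated (LiN(i-Pr)2, Me3SiCl, THF, −78 °C) to (R)-5-(tert-butyldimethylsilyloxy)-4-methyl-2-(trimethylsilyloxy)cyclohexa-1,3-diene F1. N-Bromosuccinimide (THF, −78 °C) converts this to (4R)-6-bromo-4-(tert-butyldimethylsilyloxy)-3-methylcyclohex-2-en-1-one F2. SmI2 (2.2 equiv, THF, −78 °C), added to a mixture of F2 and 19, generates a trivalent samarium enolate in the presence of the ketone under neutral conditions. Its tightly chelated aldolate should not revert, and the sequence comes back to the route at 26.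

Step 23 (deacetylation and oxa-Michael closure). Attack of the crowded tertiary hydroxyl on the enone may be slower than base-induced isomerisation of the γ-hydroxy enone or creeping methanolysis at C6. The fallback makes the O–C1' bond by electrophilic activation of the alkene before the enone exists and sets out from 29. N-Iodosuccinimide (CH2Cl2, 0 °C) forms the iodonium ion on the ring E face away from C13. The C13 hydroxyl, 1,3-diaxial to C1', opens it to the 6'-iodo spiro ether F3. Bu3SnH with azobisisobutyronitrile (toluene, 80 °C) removes the iodine to give the deiodinated C5' alcohol F4 (C6' epimers). Dess–Martin periodinane then gives the C2' acetate of the target F5. K2CO3 in MeOH now only has to cleave the exposed acetate and equilibrate C6' to the equatorial methyl, and the sequence comes back to the route at 32.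

Step 11 (directed cyclopropanation). Low reactivity of the trisubstituted alkene on the face shielded by the C10 methyl, or leakage to undirected delivery on the open face, would lower conversion or give the wrong C8 epimer. The fallback tethers the carbon to the C6 oxygen, sets out from 14 and also bypasses steps 10, 12 and 13. (Bromomethyl)chlorodimethylsilane with imidazole (CH2Cl2, rt) gives the (bromomethyl)dimethylsilyl ether F6. Slow addition of Bu3SnH and azobisisobutyronitrile (benzene, reflux) generates the α-silyl radical. This radical adds 6-exo to C8, the β-carbon of the enone, necessarily from the face of the C6 oxygen, and gives the cyclic siloxane F7. Protodesilylation with Bu4NF (DMF, 70 °C) turns the C8–CH2–Si link into the C8 methyl and frees the C6 hydroxyl, and the sequence comes back to the route at 18.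

Further compounds
F1 | step 18 | (R)-5-(tert-butyldimethylsilyloxy)-4-methyl-2-(trimethylsilyloxy)cyclohexa-1,3-diene | C[Si](C)(C)OC1=CC[C@@H](O[Si](C)(C)C(C)(C)C)C(C)=C1
F2 | step 18 | (4R)-6-bromo-4-(tert-butyldimethylsilyloxy)-3-methylcyclohex-2-en-1-one (C6 epimers) | O=C1C=C(C)[C@H](O[Si](C)(C)C(C)(C)C)CC1Br
F3 | step 23 | 6'-iodo spiro ether (ring D closed; C6' iodide anti to the ether oxygen; C5' OH; C2' OAc) | CC(=O)O[C@H]1C[C@]2(C)C[C@]3(CC[C@H]2[C@]2(C)CCCC(C)(C)[C@@H]12)O[C@@H]1[C@H](OC(C)=O)[C@H]3C[C@@H](O)[C@@]1(C)I
F4 | step 23 | deiodinated C5' alcohol (C6' epimers) | CC(=O)O[C@H]1C[C@]2(C)C[C@]3(CC[C@H]2[C@]2(C)CCCC(C)(C)[C@@H]12)O[C@@H]1[C@H](OC(C)=O)[C@H]3C[C@@H](O)C1C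
F5 | step 23 | C2' acetate of the target (C6' epimers) | CC(=O)O[C@H]1C[C@]2(C)C[C@]3(CC[C@H]2[C@]2(C)CCCC(C)(C)[C@@H]12)O[C@@H]1[C@H](OC(C)=O)[C@H]3CC(=O)C1C
F6 | step 11 | (bromomethyl)dimethylsilyl ether of the C6 hydroxy enone | BrC[Si](C)(C)O[C@H]1CC2=CC(=O)CC[C@H]2[C@]2(C)CCCC(C)(C)[C@@H]12
F7 | step 11 | cyclic siloxane C6–O–SiMe2–CH2–C8 of the 13-ketone | C[Si]1(C)O[C@H]2C[C@]3(C1)CC(=O)CC[C@H]3[C@]3(C)CCCC(C)(C)[C@@H]23
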